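The numbers of this flask were set for the occasion; the result is computed.

**Reagent balance.** In this scheme each unit of reagent charged ends in a product, in spent catalyst, in homo dimer (two per dimer) or still in the flask. So I reckon the conversion as what the charge allows, less what the dimer takes.

left-handed substrate 34 mM; reagent 68.0 mM; precatalyst 0.17 mM; right-handed substrate 34 mM; time 30 min

    reagent + free catalyst → spent catalyst (k1 = 0.0947 L mol⁻¹ s⁻¹)
    reagent + free catalyst + left-handed substrate → free catalyst + left-handed product (k2 = 9960 L² mol⁻² s⁻¹)
    left-handed substrate ⇌ right-handed substrate (k3 = 0.00174 s⁻¹)
    2 reagent → homo dimer (k4 = 0.0202 L mol⁻¹ s⁻¹)
    reagent + free catalyst + right-handed substrate → free catalyst + right-handed product (k5 = 287 L² mol⁻² s⁻¹)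
    precatalyst → free catalyst (k6 = 0.0209 s⁻¹)

- free catalyst is single-handed; left-handed substrate and right-handed substrate are mirror images of each other, charged as a racemate, each of them at the stated concentration
- a doubled species enters its step squared and goes two at a time
- the reaction counts as stopped when no species that holds the left-handed substrate and right-handed substrate together changes by six tenths of a point or more over the second half of the time
- run time (flask): 30 min

- at 30 min, what has stopped the reaction, if anything has (all of the left-handed substrate has reacted / no working catalyst is left / forward and back rates have come level / it is still moving)
- conversion of left-handed substrate and right-handed substrate together at 30 min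
- amount of left-handed product at 30 min, in percent of the left-handed substrate and right-handed substrate together charged
- amount of right-handed product at 30 min, in percent of the left-handed substrate and right-handed substrate together charged

**High end.** In the flask, one reagent per product gives a ceiling of 100% conversion. I define the dimer tax as the share of the reagent being consumed at a given moment that goes to homo dimer. With the catalyst taken as fully released, since precatalyst has a half-life of 0.55 min, shorter than the run, the tax at the charge is 4.43%. Paid throughout, it leaves 95.6%, the high end of my bracket by estimate.

**Low end.** Left-handed substrate reacts faster than right-handed, so with reagent at 34.0 mM I take left-handed substrate as steady, used as fast as racemisation supplies it. The tax there is 28.8%. Paid throughout, it leaves 71.2%, the low end by estimate.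

**Carried tax.** The mean of the two, 16.6%, is the dimer tax I carry. It gives 83.4%, a hand estimate and not a proof.

**The forecast.** It says “Reagent is the real limit”. Its verdict is: it is still moving; it gives conversion 84.3% (81.5% to 87%), left-handed product 74.7% and right-handed product 9.6%. That conversion lies inside my bracket.

**The flask.** The simulation's verdict is: it is still moving; it gives conversion 84.8%, left-handed product 75.4% and right-handed product 9.39%.

**Tax paid.** In the flask, homo dimer stands at 5.09 mM at 30.0 min, which took 15.0% of the reagent charge against my 16.6%. By then, left-handed substrate goes to product at 0.026 of its forward rate to right-handed substrate, slower, with 0.089% of the reagent left. With 41 mM of reagent, the carried tax becomes 9.07% and gives 54.8%. That neighbour flask reaches 56.6%.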